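**Retrosynthetic overview**
1. Late stage: the O6–Si bond is cleaved last; the (Z)-C=C bond of the 4-acetoxyangelate comes from a Still–Gennari olefination of a C3–O phosphonopropionate with 2-oxoethyl acetate; the isopropenyl C=C comes from dehydration of a C2 2-hydroxypropan-2-yl group.
2. Key disconnection: the C3a–C3 bond of ring B (the dihydrofuran ring), opened to an acyclic (S)-α-aryloxy-β-hydroxy aldehyde; forward, an aluminium-chelate-controlled intramolecular Friedel–Crafts hydroxyalkylation of an unfunctionalised aryl C–H.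
3. Enabling feature: C3a is the ring-A C–H para to O6, ortho to O1 and meta to the C5 acetyl, while C7 is wedged between O1 and the O6 silyl ether; the carbinol oxygen on the C2 side chain (the hydrated isopropenyl group) sits 1,3 to the C3 carbonyl oxygen, so one aluminium atom ties both oxygens into a temporary six-membered ring that forces the 2,3-cis outcome.
4. The aldehyde comes from ozonolysis of a vinyl group; the O1–C2 bond and the C2 stereocentre come from a palladium-catalysed dynamic kinetic asymmetric etherification of racemic 3-ethenyl-2,2-dimethyloxirane with 2',4'-dihydroxyacetophenone.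
5. Ring order: ring A (benzene) is purchased; ring B is the only ring made, in step 5.

Key step: step 5

Assumption: the (S,S)-ligand of step 2 is taken to deliver the (R)-configured allylic ether; should the sense of induction be the opposite, the (R,R)-ligand is used and nothing else changes.

**Step 1**
Reactants: 1 4-methylpenta-1,3-diene
Product: 2 3-ethenyl-2,2-dimethyloxirane (racemic)
Conditions: mCPBA (1.0 equiv), NaHCO3, CH2Cl2, 0 °C
Reagents that add atoms: 3-chloroperoxybenzoic acid, O=C(OO)c1cccc(Cl)c1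
Why: Prilezhaev epoxidation should take place at the more electron-rich trisubstituted double bond of the diene, the bicarbonate buffer protecting the acid-labile vinyl epoxide; no stereocontrol is needed because step 2 is a dynamic process.

**Step 2**
Reactants: 2 3-ethenyl-2,2-dimethyloxirane (racemic); 3 1-(2,4-dihydroxyphenyl)ethan-1-one
Product: 4 1-{2-hydroxy-4-[(3R)-2-hydroxy-2-methylpent-4-en-3-yl]oxyphenyl}ethan-1-one
Conditions: Pd2(dba)3·CHCl3 (1 mol %), (S,S)-DACH-phenyl ligand [(1S,2S)-N,N'-bis(2-diphenylphosphanylbenzoyl)cyclohexane-1,2-diamine] (3 mol %), CH2Cl2, rt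
Reagents that add atoms: none
Why: Tsuji–Trost allylic etherification run as a dynamic kinetic asymmetric transformation: zerovalent palladium opens the vinyl epoxide to π-allyl complexes that interconvert by π–σ–π at the CH2 terminus, the tertiary alkoxide deprotonates the more acidic, non-chelated 4-OH of 3, and the ion-paired phenoxide should attack the alkoxide-proximal (branched) terminus inside the chiral pocket, which sets the C–O stereocentre (R); the hydrogen-bonded 2-OH stays free.

**Step 3**
Reactants: 4 1-{2-hydroxy-4-[(3R)-2-hydroxy-2-methylpent-4-en-3-yl]oxyphenyl}ethan-1-one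
Product: 5 1-{4-[(3R)-2-hydroxy-2-methylpent-4-en-3-yl]oxy-2-(triisopropylsilyloxy)phenyl}ethan-1-one
Conditions: iPr3SiCl, imidazole, DMAP (cat.), DMF, 40 °C
Reagents that add atoms: chlorotri(propan-2-yl)silane, CC(C)[Si](Cl)(C(C)C)C(C)C
Why: Silylation of the phenol, the tertiary alcohol being too hindered for this chlorosilane; the bulky silyl ether later shields C7, blocks quinone-methide formation under base and keeps the phenol out of the acylation.

**Step 4**
Reactants: 5 1-{4-[(3R)-2-hydroxy-2-methylpent-4-en-3-yl]oxy-2-(triisopropylsilyloxy)phenyl}ethan-1-one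
Product: 7 (2S)-2-[4-acetyl-3-(triisopropylsilyloxy)phenoxy]-3-hydroxy-3-methylbutanal, via ozonide 6 (not isolated)
Conditions: O3, CH2Cl2, −78 °C; then Me2S, −78 °C → rt; used crude
Reagents that add atoms: ozone, [O-][O+]=O
Why: Criegee ozonolysis of the only C=C bond with neutral reductive work-up should leave the α-aryloxy stereocentre untouched (the descriptor changes to S by priority only), the arene being deactivated toward ozone by its acetyl group.

**Step 5**
Reactants: 7 (2S)-2-[4-acetyl-3-(triisopropylsilyloxy)phenoxy]-3-hydroxy-3-methylbutanal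
Product: 9 1-[(2R,3S)-3-hydroxy-2-(2-hydroxypropan-2-yl)-6-(triisopropylsilyloxy)-2,3-dihydro-1-benzofuran-5-yl]ethan-1-one (2,3-cis), via aluminium alkoxide chelate 8 (not isolated)
Conditions: Me2AlCl (2.5 equiv), CH2Cl2, −78 → −20 °C; then aq. KNaC4H4O6 (Rochelle salt), 0 °C
Reagents that add atoms: none
Why: Me2AlCl converts the tertiary hydroxyl into a chloro(methyl)aluminium alkoxide (methane lost) whose aluminium binds the aldehyde oxygen in a six-membered chelate; the activated carbonyl carbon is attacked by C3a of ring A, and the proton released on rearomatisation is consumed by the remaining Al–CH3 bond, so no Brønsted acid is left to dehydrate the benzylic carbinol. The closest known reaction type is the Lewis-acid intramolecular Friedel–Crafts hydroxyalkylation of α-aryloxy carbonyl compounds (the first stage of the classical cyclodehydration to benzofurans), here held at the alkoxide stage and combined with chelation-controlled carbonyl addition. Ring B closes in a 5-exo-trig mode at the C=O group. The new C3 stereocentre is controlled by the resident C2 stereocentre through the chelate: the carbonyl oxygen is held syn to the C2–C(CH3)2O bond, so the C3–O bond and the C2 side chain should end up cis, while C2 itself is not touched. The step needs regioselectivity for C3a over C7 and must stop before benzofuran formation: C3a is para to the C6 silyloxy group and ortho to O1, whereas C7 is flanked by O1 and the bulky silyl ether, and the covalent cyclic aluminium dialkoxide is a poor leaving group at low temperature. The aldehyde reacts in preference to the acetyl group because it is the stronger electrophile and the only carbonyl held in the chelate.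

**Step 6**
Reactants: 10 ethyl 2-[bis(2,2,2-trifluoroethoxy)phosphoryl]propanoate
Product: 11 2-[bis(2,2,2-trifluoroethoxy)phosphoryl]propanoic acid (racemic)
Conditions: LiOH·H2O (1.1 equiv), THF/H2O, 0 °C; then 1 M HCl
Reagents that add atoms: lithium hydroxide, [Li+].[OH-]
Why: Saponification of the carboxylic ester with one equivalent of hydroxide at 0 °C should cleave the C-ester faster than the phosphonate esters.

**Step 7**
Reactants: 9 1-[(2R,3S)-3-hydroxy-2-(2-hydroxypropan-2-yl)-6-(triisopropylsilyloxy)-2,3-dihydro-1-benzofuran-5-yl]ethan-1-one; 11 2-[bis(2,2,2-trifluoroethoxy)phosphoryl]propanoic acid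
Product: 12 (2R,3S)-5-acetyl-2-(2-hydroxypropan-2-yl)-6-(triisopropylsilyloxy)-2,3-dihydro-1-benzofuran-3-yl 2-[bis(2,2,2-trifluoroethoxy)phosphoryl]propanoate (both epimers at the phosphonate α-carbon)
Conditions: DCC, DMAP (cat.), CH2Cl2, 0 °C → rt
Reagents that add atoms: none
Why: Steglich esterification should acylate only the secondary C3–OH (the tertiary alcohol is inert and the phenol is silylated) with retention at C3; the epimeric α-carbon is irrelevant because it becomes sp2 in step 9.

**Step 8**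
Reactants: 12 (2R,3S)-5-acetyl-2-(2-hydroxypropan-2-yl)-6-(triisopropylsilyloxy)-2,3-dihydro-1-benzofuran-3-yl 2-[bis(2,2,2-trifluoroethoxy)phosphoryl]propanoate
Product: 13 (2S,3S)-5-acetyl-2-(prop-1-en-2-yl)-6-(triisopropylsilyloxy)-2,3-dihydro-1-benzofuran-3-yl 2-[bis(2,2,2-trifluoroethoxy)phosphoryl]propanoate
Conditions: Burgess reagent (methyl N-(triethylammoniosulfonyl)carbamate), toluene, 50 °C
Reagents that add atoms: none
Why: Burgess dehydration (syn elimination of the tertiary sulfamate) should remove one of the six methyl hydrogens rather than the single C2–H, as in the known dehydrations of 2-(2-hydroxypropan-2-yl)-2,3-dihydrobenzofurans to isopropenyl compounds; C2 and C3 are not touched (the C2 descriptor changes to S by priority only).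

**Step 9**
Reactants: 13 (2S,3S)-5-acetyl-2-(prop-1-en-2-yl)-6-(triisopropylsilyloxy)-2,3-dihydro-1-benzofuran-3-yl 2-[bis(2,2,2-trifluoroethoxy)phosphoryl]propanoate; 14 2-oxoethyl acetate
Product: 15 (2S,3S)-5-acetyl-2-(prop-1-en-2-yl)-6-(triisopropylsilyloxy)-2,3-dihydro-1-benzofuran-3-yl (2Z)-4-acetoxy-2-methylbut-2-enoate
Conditions: KN(SiMe3)2 (1.0 equiv), 18-crown-6, THF, −78 °C; then 14, −78 °C
Reagents that add atoms: none
Why: Still–Gennari variant of the Horner–Wadsworth–Emmons olefination: the bis(trifluoroethyl) phosphonate with a dissociated potassium counter-ion eliminates rapidly from the kinetic adduct and should give the (Z)-trisubstituted enoate, one equivalent of base deprotonating only the phosphonate, which is far more acidic than the methyl ketone.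

**Step 10**
Reactants: 15 (2S,3S)-5-acetyl-2-(prop-1-en-2-yl)-6-(triisopropylsilyloxy)-2,3-dihydro-1-benzofuran-3-yl (2Z)-4-acetoxy-2-methylbut-2-enoate
Product: 16 (2S,3S)-5-acetyl-6-hydroxy-2-(prop-1-en-2-yl)-2,3-dihydro-1-benzofuran-3-yl (2Z)-4-acetoxy-2-methylbut-2-enoate
Conditions: Bu4NF, AcOH (1:1), THF, 0 °C
Reagents that add atoms: none
Why: Fluoride cleavage of the aryl silyl ether, buffered with acetic acid so that no free phenoxide builds up that could expel the para-benzylic carboxylate; the esters and both alkenes should be untouched.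

**Compound list**
1 | 4-methylpenta-1,3-diene | C=CC=C(C)C | starting material
2 | 3-ethenyl-2,2-dimethyloxirane (racemic) | CC1(C)OC1C=C | intermediate
3 | 1-(2,4-dihydroxyphenyl)ethan-1-one (2',4'-dihydroxyacetophenone) | CC(=O)c1ccc(O)cc1O | starting material
4 | 1-{2-hydroxy-4-[(3R)-2-hydroxy-2-methylpent-4-en-3-yl]oxyphenyl}ethan-1-one | CC(C)(O)[C@@H](C=C)Oc1ccc(C(C)=O)c(O)c1 | intermediate
5 | 1-{4-[(3R)-2-hydroxy-2-methylpent-4-en-3-yl]oxy-2-(triisopropylsilyloxy)phenyl}ethan-1-one | CC(C)(O)[C@@H](C=C)Oc1ccc(C(C)=O)c(O[Si](C(C)C)(C(C)C)C(C)C)c1 | intermediate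
6 | 1-{4-[(1S)-2-hydroxy-2-methyl-1-(1,2,4-trioxolan-3-yl)propoxy]-2-(triisopropylsilyloxy)phenyl}ethan-1-one (ozonide, both epimers at the trioxolane carbon) | CC(C)(O)[C@@H](C1OCOO1)Oc1ccc(C(C)=O)c(O[Si](C(C)C)(C(C)C)C(C)C)c1 | intermediate (not isolated)
7 | (2S)-2-[4-acetyl-3-(triisopropylsilyloxy)phenoxy]-3-hydroxy-3-methylbutanal | CC(C)(O)[C@@H](C=O)Oc1ccc(C(C)=O)c(O[Si](C(C)C)(C(C)C)C(C)C)c1 | intermediate
8 | chloro(methyl)aluminium alkoxide of 7 at the tertiary oxygen, aldehyde oxygen bound to aluminium (six-membered chelate) | CC(C)(O[Al](C)Cl)[C@@H](C=O)Oc1ccc(C(C)=O)c(O[Si](C(C)C)(C(C)C)C(C)C)c1 | intermediate (not isolated)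
9 | 1-[(2R,3S)-3-hydroxy-2-(2-hydroxypropan-2-yl)-6-(triisopropylsilyloxy)-2,3-dihydro-1-benzofuran-5-yl]ethan-1-one | CC(C)(O)[C@@H]1Oc2cc(O[Si](C(C)C)(C(C)C)C(C)C)c(C(C)=O)cc2[C@@H]1O | intermediate
10 | ethyl 2-[bis(2,2,2-trifluoroethoxy)phosphoryl]propanoate | CCOC(=O)C(C)P(=O)(OCC(F)(F)F)OCC(F)(F)F | starting material
11 | 2-[bis(2,2,2-trifluoroethoxy)phosphoryl]propanoic acid | CC(C(=O)O)P(=O)(OCC(F)(F)F)OCC(F)(F)F | intermediate
12 | (2R,3S)-5-acetyl-2-(2-hydroxypropan-2-yl)-6-(triisopropylsilyloxy)-2,3-dihydro-1-benzofuran-3-yl 2-[bis(2,2,2-trifluoroethoxy)phosphoryl]propanoate | CC(C)(O)[C@@H]1Oc2cc(O[Si](C(C)C)(C(C)C)C(C)C)c(C(C)=O)cc2[C@@H]1OC(=O)C(C)P(=O)(OCC(F)(F)F)OCC(F)(F)F | intermediate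
13 | (2S,3S)-5-acetyl-2-(prop-1-en-2-yl)-6-(triisopropylsilyloxy)-2,3-dihydro-1-benzofuran-3-yl 2-[bis(2,2,2-trifluoroethoxy)phosphoryl]propanoate | C=C(C)[C@@H]1Oc2cc(O[Si](C(C)C)(C(C)C)C(C)C)c(C(C)=O)cc2[C@@H]1OC(=O)C(C)P(=O)(OCC(F)(F)F)OCC(F)(F)F | intermediate
14 | 2-oxoethyl acetate (acetoxyacetaldehyde) | CC(=O)OCC=O | starting material
15 | (2S,3S)-5-acetyl-2-(prop-1-en-2-yl)-6-(triisopropylsilyloxy)-2,3-dihydro-1-benzofuran-3-yl (2Z)-4-acetoxy-2-methylbut-2-enoate | C=C(C)[C@@H]1Oc2cc(O[Si](C(C)C)(C(C)C)C(C)C)c(C(C)=O)cc2[C@@H]1OC(=O)/C(C)=C\COC(C)=O | intermediate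
16 | (2S,3S)-5-acetyl-6-hydroxy-2-(prop-1-en-2-yl)-2,3-dihydro-1-benzofuran-3-yl (2Z)-4-acetoxy-2-methylbut-2-enoate | C=C(C)[C@@H]1Oc2cc(O)c(C(C)=O)cc2[C@@H]1OC(=O)/C(C)=C\COC(C)=O | target

**Step count**
Total: 10 steps. Longest linear sequence: 9 steps (steps 1, 2, 3, 4, 5, 7, 8, 9, 10); step 6 is a one-step side branch.

**Steps most likely to fail, with fallbacks**

Step 5. What may go wrong: retro-aldol loss of acetone from the aluminium aldolate; ionisation of the benzylic C3–O bond followed by loss of the C2 proton (aromatisation to the benzofuran); attack at C7; or too low a nucleophilicity of the acetyl-bearing arene. The fallback reverses the polarity of the aryl carbon and closes the same bond from an aryl halide; it sets out from 4 and returns at 9. Iodination para to the free phenol (N-iodosuccinimide, cat. CF3CO2H, MeCN, 0 °C) should give 1-{2-hydroxy-4-[(3R)-2-hydroxy-2-methylpent-4-en-3-yl]oxy-5-iodophenyl}ethan-1-one F1. Silylation as in step 3 gives 1-{4-[(3R)-2-hydroxy-2-methylpent-4-en-3-yl]oxy-5-iodo-2-(triisopropylsilyloxy)phenyl}ethan-1-one F2, and ozonolysis as in step 4 gives (2S)-2-[4-acetyl-2-iodo-5-(triisopropylsilyloxy)phenoxy]-3-hydroxy-3-methylbutanal F3. An intramolecular Nozaki–Hiyama–Kishi reaction (CrCl2 in excess, NiCl2 cat., DMF, rt) then adds the aryl–chromium species to the aldehyde under neutral, non-ionising conditions, with the site fixed by the iodine, and gives 9; a trans isomer, if formed, would be separated.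

Step 2. What may go wrong: attack of the phenoxide at the unhindered CH2 terminus (linear ether), or low enantioselectivity at an allyl carbon next to a quaternary centre. The fallback takes the stereocentre from a Sharpless epoxide and makes the C–O bond by epoxide opening; it sets out from 3 and returns at 7. Sharpless asymmetric epoxidation of commercial 3-methylbut-2-en-1-ol (Ti(OiPr)4, L-(+)-diethyl tartrate, tBuOOH, 4 Å molecular sieves, CH2Cl2, −20 °C) gives [(2S)-3,3-dimethyloxiran-2-yl]methanol F4, which is benzylated (NaH, BnBr, THF) to (2S)-2-[(benzyloxy)methyl]-3,3-dimethyloxirane F5. The 4-phenoxide of 3 (Cs2CO3, DMF, 90 °C) should open F5 at the secondary carbon with inversion to give 1-{4-[(2R)-1-(benzyloxy)-3-hydroxy-3-methylbutan-2-yl]oxy-2-hydroxyphenyl}ethan-1-one F6. Silylation as in step 3 gives 1-{4-[(2R)-1-(benzyloxy)-3-hydroxy-3-methylbutan-2-yl]oxy-2-(triisopropylsilyloxy)phenyl}ethan-1-one F7, hydrogenolysis (H2, Pd/C, EtOAc) gives 1-{4-[(2R)-1,3-dihydroxy-3-methylbutan-2-yl]oxy-2-(triisopropylsilyloxy)phenyl}ethan-1-one F8, and Dess–Martin oxidation of the primary alcohol (NaHCO3, CH2Cl2) gives 7.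

Step 8. What may go wrong: loss of the C2 proton instead of a methyl proton (exocyclic enol ether that goes on to the benzofuran), or participation of the neighbouring C3 ester carbonyl in the ionising tertiary centre (acyl shift). The fallback makes the isopropenyl group before the ester is attached, by a base-mediated E2 elimination with the C3 oxygen masked as a non-participating silyl ether; it sets out from 9 and returns at 13. Selective silylation of the secondary hydroxyl (Et3SiCl, imidazole, CH2Cl2, 0 °C) gives 1-[(2R,3S)-2-(2-hydroxypropan-2-yl)-3-(triethylsilyloxy)-6-(triisopropylsilyloxy)-2,3-dihydro-1-benzofuran-5-yl]ethan-1-one F9. SOCl2 in pyridine at 0 °C should dehydrate through the tertiary chlorosulfite, pyridine removing an unhindered methyl proton, to give 1-[(2S,3S)-2-(prop-1-en-2-yl)-3-(triethylsilyloxy)-6-(triisopropylsilyloxy)-2,3-dihydro-1-benzofuran-5-yl]ethan-1-one F10. HF·pyridine (THF/pyridine, 0 °C) removes the alkyl silyl ether in the presence of the aryl silyl ether to give 1-[(2S,3S)-3-hydroxy-2-(prop-1-en-2-yl)-6-(triisopropylsilyloxy)-2,3-dihydro-1-benzofuran-5-yl]ethan-1-one F11, which is esterified with 11 as in step 7 to give 13.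

**Further compounds**
F1 | step 5 | 1-{2-hydroxy-4-[(3R)-2-hydroxy-2-methylpent-4-en-3-yl]oxy-5-iodophenyl}ethan-1-one | CC(C)(O)[C@@H](C=C)Oc1cc(O)c(C(C)=O)cc1I
F2 | step 5 | 1-{4-[(3R)-2-hydroxy-2-methylpent-4-en-3-yl]oxy-5-iodo-2-(triisopropylsilyloxy)phenyl}ethan-1-one | CC(C)(O)[C@@H](C=C)Oc1cc(O[Si](C(C)C)(C(C)C)C(C)C)c(C(C)=O)cc1I
F3 | step 5 | (2S)-2-[4-acetyl-2-iodo-5-(triisopropylsilyloxy)phenoxy]-3-hydroxy-3-methylbutanal | CC(C)(O)[C@@H](C=O)Oc1cc(O[Si](C(C)C)(C(C)C)C(C)C)c(C(C)=O)cc1I
F4 | step 2 | [(2S)-3,3-dimethyloxiran-2-yl]methanol | CC1(C)O[C@H]1CO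
F5 | step 2 | (2S)-2-[(benzyloxy)methyl]-3,3-dimethyloxirane | CC1(C)O[C@H]1COCc1ccccc1
F6 | step 2 | 1-{4-[(2R)-1-(benzyloxy)-3-hydroxy-3-methylbutan-2-yl]oxy-2-hydroxyphenyl}ethan-1-one | CC(C)(O)[C@@H](COCc1ccccc1)Oc1ccc(C(C)=O)c(O)c1
F7 | step 2 | 1-{4-[(2R)-1-(benzyloxy)-3-hydroxy-3-methylbutan-2-yl]oxy-2-(triisopropylsilyloxy)phenyl}ethan-1-one | CC(C)(O)[C@@H](COCc1ccccc1)Oc1ccc(C(C)=O)c(O[Si](C(C)C)(C(C)C)C(C)C)c1
F8 | step 2 | 1-{4-[(2R)-1,3-dihydroxy-3-methylbutan-2-yl]oxy-2-(triisopropylsilyloxy)phenyl}ethan-1-one | CC(C)(O)[C@@H](CO)Oc1ccc(C(C)=O)c(O[Si](C(C)C)(C(C)C)C(C)C)c1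
F9 | step 8 | 1-[(2R,3S)-2-(2-hydroxypropan-2-yl)-3-(triethylsilyloxy)-6-(triisopropylsilyloxy)-2,3-dihydro-1-benzofuran-5-yl]ethan-1-one | CC(C)(O)[C@@H]1Oc2cc(O[Si](C(C)C)(C(C)C)C(C)C)c(C(C)=O)cc2[C@@H]1O[Si](CC)(CC)CC
F10 | step 8 | 1-[(2S,3S)-2-(prop-1-en-2-yl)-3-(triethylsilyloxy)-6-(triisopropylsilyloxy)-2,3-dihydro-1-benzofuran-5-yl]ethan-1-one | C=C(C)[C@@H]1Oc2cc(O[Si](C(C)C)(C(C)C)C(C)C)c(C(C)=O)cc2[C@@H]1O[Si](CC)(CC)CC
F11 | step 8 | 1-[(2S,3S)-3-hydroxy-2-(prop-1-en-2-yl)-6-(triisopropylsilyloxy)-2,3-dihydro-1-benzofuran-5-yl]ethan-1-one | C=C(C)[C@@H]1Oc2cc(O[Si](C(C)C)(C(C)C)C(C)C)c(C(C)=O)cc2[C@@H]1O
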